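## Structural features

Atom labels (O2, C1, C3 to C8a) follow the isochromene numbering of the target throughout.

The target is a 6,7-dihydro-1H-isochromen-8(5H)-one. A pyran ring (C1, O2, C3, C4) is fused through the C4a=C8a double bond to a cyclohexenone ring (C5 to C8), so that O2–C3=C4–C4a=C8a–C8=O is one continuous push–pull dienone. C3 carries a trans (2S,3R)-3-methyloxiranyl group, which makes the epoxide a vinyl epoxide on an enol ether carbon. In the carbocycle, C6 (R) bears the orsellinate ester and the neighbouring C7 (R) is a fully substituted carbinol with methyl and hydroxyl, the two oxygens being cis. C7 lies next to the C8 ketone, so C7–C8 is a tertiary α-ketol. The epoxide pair is too far from C6/C7 for any relay of configuration, so two enantiopure building blocks are needed. The fragile points are: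

- the vinyl epoxide (acid, nucleophiles, zerovalent palladium, hydrogen);
- the dienyl ether (acid);
- the α-ketol (base-induced acyloin scrambling or retro-aldol);
- the C6 ester, which a base can expel through the C5 dienolate to leave a cyclohexa-2,4-dienone.

The real difficulty is the cis C6/C7 pair, with a quaternary C7 wedged between a ketone and an acylated carbinol, and a hindered ester that must be made late under near-neutral conditions. The key step uses the array C8(=O)–C7(CH3)(OH)–C6(O): it is the α-ketol isomer of a 1-acetylcyclopent-2-en-1-ol in which C6 is bonded to C8, and ring enlargement is driven by the conjugation that C8=O gains with C8a=C4a.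

## Logic of the disconnections

**25 ⇒ 24.** The two aryl O–H bonds are traced back to aryl O–Si bonds. The phenols must be masked while the ester is made, and buffered fluoride is the one unmasking that touches neither the vinyl epoxide, the dienyl ether nor the C6 ester. Hydrogenolysis, acid and zerovalent palladium are all excluded by the epoxide. The forward step must stay non-basic, because base could expel the C6 carboxylate through the C5 dienolate.

**24 ⇒ 20 + 23.** The ester bond between the benzoyl carbon and O6 is cut. This separates the aromatic ring from the bicyclic core and makes the route convergent. The forward step must acylate a secondary hydroxyl next to a quaternary carbon with a doubly ortho-substituted aroyl chloride, and must leave the tertiary C7 hydroxyl alone. The pyran has to be closed before this point, since a base-mediated ring closure after acylation would invite loss of the carboxylate.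

**23 ⇒ 22 ⇒ 21.** The acyl C–Cl bond and three O–Si bonds are cut. Exhaustive silylation followed by direct conversion of the silyl ester into the acid chloride avoids any free-acid intermediate and any selective hydrolysis.

**20 ⇒ 17.** The O2–C3 bond of the pyran is cut, and the oxygens on C1 and C6 are returned to the same kind of silyl ether. The alkyne on C4a is conjugated with the C8 ketone, so C3 is the δ-position of a 1,6-acceptor and oxygen arrives there in the 6-endo mode. The disconnection removes one ring and replaces the vinyl epoxide and dienyl ether by a sturdier propargylic epoxide and enynone. Using one silyl type on both oxygens lets a single fluoride treatment free both hydroxyls and close the ring, which a benzyl-type ether on the C1 oxygen would not allow. The forward step must deliver oxygen to C3 and not to C4, and must avoid π-acidic metal catalysts, which rearrange propargylic epoxides.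

**17 ⇒ 16.** This is the key disconnection: the C6–C7 bond is cut and C6 is reconnected to C8. The six-membered ring with its quaternary carbinol becomes a cyclopentenol bearing an acetyl group, and the C7 problem is reduced to a carbonyl addition controlled by C6. The forward step requires that C6 and not C8a migrates, and that the carbinol oxygen and the acetyl oxygen are held syn while the carbinol oxygen is cis to the C6 oxygen.

**16 ⇒ 12 + 13.** The C7–C8 bond is cut, so C7 and its methyl group come from an acetyl anion equivalent. The forward addition must be 1,2, must occur on the face opposite the C6 silyloxy group, and the masked acetyl group must be released without harm to the epoxide or the tertiary allylic alcohol.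

**12 ⇒ 11 ⇒ 9 + 4.** The C4–C4a bond is cut and the ketone oxygen is returned from C8 to C4a. Acetylide addition to the carbonyl of 9, followed by oxidative transposition, joins the two chiral fragments and places the ketone next to the silyloxy carbon. The oxidant must tolerate the epoxide and both silyl ethers.

**9 ⇒ 8 ⇒ 6 + 7 ⇒ 5.** An O–Si bond, the C1–C8a bond and a C8a–I bond are cut. The hydroxymethyl carbon is introduced by α-iodination and Stille coupling on the parent enone. α-Iodination is most dependable on a β-unsubstituted enone, so it is placed before the alkyne is attached and not after.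

**4 ⇒ 2 ⇒ 1.** The C3≡C4 bond (one-carbon homologation of an aldehyde) and the two epoxide C–O bonds are cut. Both epoxide stereocentres then come from one catalytic asymmetric epoxidation of an E-allylic alcohol. The small intermediates are volatile and water-soluble, so the forward steps need non-aqueous handling.

## Other disconnections considered

**Alternative 1:** The cut is through C4a–C8a and O2–C1, so both rings are opened to the acyclic (Z)-β-iodoenone A1, which carries the vinyl ketone and the epoxy ketone. In the forward sense Pd(OAc)2, PPh3 and Ag2CO3 should bring about a 6-exo Heck cyclisation, then β-hydride elimination and an oxa-6π electrocyclisation to give the bis(triethylsilyl) ether A2.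

- In its favour: both rings and the complete dienone form in one operation. C6 and C7 are set earlier in an open chain by reagent control, so their relation does not depend on a chelated transition state. On this point the alternative is at least the equal of the chosen plan, and in predictability probably the better. No protecting group is needed on the C1 oxygen.
- Against it here: A1 combines a polymerisable vinyl ketone, a Z-iodoenone whose geometry must survive, and an α,β-epoxy ketone that zerovalent palladium can isomerise to a β-diketone. The product A2 is a vinyl epoxide that the same catalyst can ionise. The exo mode must also beat 7-endo closure at the electronically preferred terminal carbon.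
- Comparison: the chosen plan builds the rings one at a time by ionic steps and never exposes the epoxide to a transition metal. In step count the two are comparable, since A2 needs only desilylation to reach 20 but A1 itself requires a multistep assembly.

**Alternative 2:** The cuts are C4–C4a and C1–C8a. In the forward sense the enone A3 undergoes conjugate alkynylation by the alane A4 under Ni(acac)2 and i-Bu2AlH (a zerovalent nickel catalyst formed in the flask), and the C8a position is then trapped with formaldehyde A5 to give the trans-disubstituted cyclohexanone A6.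

- In its favour: two C–C bonds form in a three-component reaction. The cis C6/C7 diol is fixed in A3 before the coupling, which is as secure as, or more secure than, relying on a rearrangement. The hydroxymethyl group is introduced without tin, which is better than the Stille coupling of the chosen plan in waste and toxicity.
- Against it here: A6 is at the wrong oxidation level. The two new stereocentres are sacrificial, and a dehydrogenation beside an α-hydroxymethyl ketone is needed, a setting prone to retro-aldol loss of formaldehyde or elimination to an exo-methylene ketone. The alane cannot carry the epoxide, because an aluminium acetylide would open it. The epoxide must therefore be made late by a catalyst-controlled epoxidation of the propenyl group in the presence of the dienone.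
- Comparison: in the chosen plan the epoxide configuration comes from an early, reliable Sharpless step, and the C4a=C8a double bond is present from the start. The alternative is more convergent in its key step but needs a longer endgame.

**Alternative 3:** The cut is C5–C6. The precursor is the 4-methyl-2H-pyran keto aldehyde A7. In the forward sense soft enolisation with MgBr2·OEt2 and i-Pr2NEt deprotonates the C4a methyl group, and an intramolecular vinylogous aldol addition to the chelated aldehyde closes the carbocycle to A8.

- In its favour: the pyran and the epoxide side chain are settled early. The ring closure is mild. A8 emerges with the C6 hydroxyl free and the C7 hydroxyl silylated, which is the ideal differentiation for the esterification and better than the diol 20 of the chosen plan, where selectivity rests on steric difference alone. α-Attack is impossible because C8a is fully substituted, so regiochemistry is not in question.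
- Against it here: A7 is a monocyclic 2H-pyran, a class that can ring-open electrocyclically. It is also a non-enolisable β-keto aldehyde, open to retro-Claisen deformylation. MgBr2 is a classical reagent for turning epoxides into bromohydrins. The cis relation at C6 depends on which pair of oxygens magnesium bridges, and a triethylsilyl ether is a poor ligand. The aldol is also reversible, without a strong thermodynamic bias.
- Comparison: the chosen plan takes C6 from an enantiopure commercial building block and sets C7 through a rigid five-membered chelate under thermodynamic control. Step counts are similar.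

Key step: step 9

Remark on the chemistry: 11 is drawn as the carbinol epimer expected from attack anti to the ring silyloxy group. The other epimer serves equally, because step 7 removes that stereocentre. (Tributylstannyl)methanol and dimethyl (1-diazo-2-oxopropyl)phosphonate are taken as purchased reagents.

## Route

Step 1
Reactants: 1 (E)-crotyl alcohol
Product: 2 [(2R,3R)-3-methyloxiran-2-yl]methanol
Conditions: Ti(O-i-Pr)4 (cat.), D-(−)-diisopropyl tartrate (cat.), t-BuOOH, 4 Å MS, CH2Cl2, −20 °C; non-aqueous work-up
Reagents that add atoms: tert-butyl hydroperoxide, CC(C)(C)OO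
Why: Sharpless asymmetric epoxidation; with the D-(−)-tartrate ligand the titanium peroxo complex delivers oxygen to the face of the E-allylic alcohol that gives the (2R,3R)-trans-epoxide, setting both epoxide stereocentres at once.

Step 2
Reactants: 2 [(2R,3R)-3-methyloxiran-2-yl]methanol
Product: 4 (2R,3R)-2-ethynyl-3-methyloxirane, via (2S,3R)-3-methyloxirane-2-carbaldehyde 3 (not isolated)
Conditions: PhI(OAc)2, TEMPO (cat.), CH2Cl2, rt; then MeOH, K2CO3, dimethyl (1-diazo-2-oxopropyl)phosphonate, 0 °C → rt; product kept as a solution
Reagents that add atoms: dimethyl (1-diazo-2-oxopropyl)phosphonate, CC(=O)C(=[N+]=[N-])P(=O)(OC)OC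
Why: Oxoammonium (TEMPO) oxidation gives the epoxy aldehyde without epoxide opening, and Ohira–Bestmann (Seyferth–Gilbert) homologation in the same flask converts CHO into C≡CH through the alkylidene carbene; the epoxide carbons are not involved, and telescoping avoids isolating the volatile aldehyde.

Step 3
Reactants: 5 (R)-4-[(tert-butyldimethylsilyl)oxy]cyclopent-2-en-1-one
Product: 6 (R)-4-[(tert-butyldimethylsilyl)oxy]-2-iodocyclopent-2-en-1-one
Conditions: I2, pyridine, CH2Cl2, 0 °C → rt
Reagents that add atoms: iodine, II
Why: α-Iodination of an enone by pyridine conjugate addition, iodination of the enolate and elimination; a β-unsubstituted cyclopentenone is the best substrate class for it, and the weak amine base at 0 °C should not trigger loss of the β-silyloxy group.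

Step 4
Reactants: 6 (R)-4-[(tert-butyldimethylsilyl)oxy]-2-iodocyclopent-2-en-1-one; 7 (tributylstannyl)methanol
Product: 8 (R)-4-[(tert-butyldimethylsilyl)oxy]-2-(hydroxymethyl)cyclopent-2-en-1-one
Conditions: Pd(PPh3)4 (cat.), CuI (cat.), 1,4-dioxane, 80 °C
Reagents that add atoms: none
Why: Stille coupling; the electron-poor alkenyl iodide adds readily to zerovalent palladium and the hydroxymethyl group is transferred from tin in preference to butyl, under neutral conditions that spare the base-sensitive β-silyloxy ketone.

Step 5
Reactants: 8 (R)-4-[(tert-butyldimethylsilyl)oxy]-2-(hydroxymethyl)cyclopent-2-en-1-one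
Product: 9 (R)-4-[(tert-butyldimethylsilyl)oxy]-2-{[(tert-butyldimethylsilyl)oxy]methyl}cyclopent-2-en-1-one
Conditions: TBSCl, imidazole, CH2Cl2, 0 °C → rt
Reagents that add atoms: tert-butyldimethylsilyl chloride, CC(C)(C)[Si](C)(C)Cl
Why: Standard silylation of a primary alcohol; the same silyl group as on the ring oxygen is chosen so that one fluoride treatment can later free both oxygens.

Step 6
Reactants: 4 (2R,3R)-2-ethynyl-3-methyloxirane; 9 (R)-4-[(tert-butyldimethylsilyl)oxy]-2-{[(tert-butyldimethylsilyl)oxy]methyl}cyclopent-2-en-1-one
Product: 11 (1R,4R)-4-[(tert-butyldimethylsilyl)oxy]-2-{[(tert-butyldimethylsilyl)oxy]methyl}-1-{[(2R,3R)-3-methyloxiran-2-yl]ethynyl}cyclopent-2-en-1-ol, via lithium acetylide 10 (not isolated)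
Conditions: 4, n-BuLi, THF, −78 °C; anhydrous CeCl3, −78 °C; then 9, −78 °C; aq. NH4Cl
Reagents that add atoms: none
Why: 1,2-Addition of an alkynyl organometallic to an enone carbonyl; CeCl3 raises carbonyl electrophilicity and lowers basicity, which suppresses C5 enolisation and loss of silanolate. Attack should be mainly anti to the silyloxy group, but the new carbinol centre is erased in step 7.

Step 7
Reactants: 11 (1R,4R)-4-[(tert-butyldimethylsilyl)oxy]-2-{[(tert-butyldimethylsilyl)oxy]methyl}-1-{[(2R,3R)-3-methyloxiran-2-yl]ethynyl}cyclopent-2-en-1-ol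
Product: 12 (R)-5-[(tert-butyldimethylsilyl)oxy]-2-{[(tert-butyldimethylsilyl)oxy]methyl}-3-{[(2R,3R)-3-methyloxiran-2-yl]ethynyl}cyclopent-2-en-1-one
Conditions: pyridinium chlorochromate [C5H5NH][CrO3Cl], powdered 4 Å MS, CH2Cl2, rt
Reagents that add atoms: pyridinium chlorochromate, [O-][Cr](=O)(=O)Cl.c1cc[nH+]cc1
Why: Dauben–Babler oxidative 1,3-transposition: the tertiary chromate ester undergoes a [3,3] shift to the secondary allylic chromate, which hexavalent chromium oxidises to the enone, the carbonyl oxygen coming from the reagent. The driving force is the tetrasubstituted alkene conjugated with alkyne and ketone, and the silyloxy stereocentre is not touched.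

Step 8
Reactants: 12 (R)-5-[(tert-butyldimethylsilyl)oxy]-2-{[(tert-butyldimethylsilyl)oxy]methyl}-3-{[(2R,3R)-3-methyloxiran-2-yl]ethynyl}cyclopent-2-en-1-one; 13 ethyl vinyl ether
Product: 16 1-[(1S,5R)-5-[(tert-butyldimethylsilyl)oxy]-2-{[(tert-butyldimethylsilyl)oxy]methyl}-1-hydroxy-3-{[(2R,3R)-3-methyloxiran-2-yl]ethynyl}cyclopent-2-en-1-yl]ethan-1-one, via (1-ethoxyvinyl)lithium 14 (not isolated), via 1-ethoxyvinyl carbinol 15 (not isolated)
Conditions: 13, t-BuLi, THF, −78 → 0 °C; then 12, −78 °C; then 1 M aq. oxalic acid, 0 °C
Reagents that add atoms: water, O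
Why: 1-Ethoxyvinyllithium is a hard acetyl anion equivalent that adds 1,2 to the carbonyl (the β-carbon is fully substituted) from the face opposite the adjacent C–OSi bond, which sets the carbinol with its hydroxyl cis to the silyloxy group. The enol ether then hydrolyses to the methyl ketone under mild acid, which spares the epoxide, the silyl ethers and the tertiary allylic alcohol.

Step 9
Reactants: 16 1-[(1S,5R)-5-[(tert-butyldimethylsilyl)oxy]-2-{[(tert-butyldimethylsilyl)oxy]methyl}-1-hydroxy-3-{[(2R,3R)-3-methyloxiran-2-yl]ethynyl}cyclopent-2-en-1-yl]ethan-1-one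
Product: 17 (5R,6R)-5-[(tert-butyldimethylsilyl)oxy]-2-{[(tert-butyldimethylsilyl)oxy]methyl}-6-hydroxy-6-methyl-3-{[(2R,3R)-3-methyloxiran-2-yl]ethynyl}cyclohex-2-en-1-one
Conditions: Al(O-t-Bu)3, toluene, 80 °C; aq. potassium sodium tartrate work-up
Reagents that add atoms: none
Why: Ligand exchange gives the aluminium alkoxide of the tertiary carbinol, and aluminium bridges this oxygen and the acetyl oxygen in a five-membered chelate that holds the O–C8–C7=O unit syn-periplanar and activates the acetyl carbon. C6, the ring carbon bearing the silyloxy group, then migrates suprafacially with retention from C8 to C7 while C8–O becomes the ketone; this is an α-ketol (acyloin) rearrangement, the known ring-enlarging isomerisation of 1-acylcycloalkanols to 2-hydroxy-2-alkylcycloalkanones. No ring is closed by a cyclisation: the cyclopentene becomes the cyclohexenone through the 1,2-shift, which forms C6–C7 and breaks C6–C8. The new stereocentre C7 is fixed by the chelate: with the carbinol oxygen cis to C6–OSi (from step 8) and the carbonyl oxygen eclipsing it, C6 reaches the face of the acetyl group that leaves the new hydroxyl cis to the C6 oxygen, that is 6R,7R in the target numbering. The step needs C6 and not the alkenyl carbon C8a to migrate; the shift is reversible, and only C6 migration gives a ketone conjugated with C8a=C4a and the alkyne in an unstrained ring, so that isomer is the thermodynamic sink while the non-conjugated ketol from C8a migration can revert. The bulky silyl ethers are poor ligands, so aluminium is not diverted to a chelate with the C6 oxygen, and Al(O-t-Bu)3 is a weak, non-nucleophilic Lewis acid that should leave the propargylic epoxide intact.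

Step 10
Reactants: 17 (5R,6R)-5-[(tert-butyldimethylsilyl)oxy]-2-{[(tert-butyldimethylsilyl)oxy]methyl}-6-hydroxy-6-methyl-3-{[(2R,3R)-3-methyloxiran-2-yl]ethynyl}cyclohex-2-en-1-one
Product: 20 (6R,7R)-6,7-dihydroxy-7-methyl-3-[(2S,3R)-3-methyloxiran-2-yl]-6,7-dihydro-1H-isochromen-8(5H)-one, via hydroxymethyl ynenone 18 (not isolated), via 6-O-silyl bicyclic ketol 19 (not isolated)
Conditions: n-Bu4NF, THF, 0 °C → rt; aq. NH4Cl
Reagents that add atoms: none
Why: Fluoride cleaves the primary allylic silyl ether first, and the freed alkoxide adds to C3, the δ-carbon of the ynenone, in a 6-endo-dig oxa-Michael (1,6) addition, since the 5-exo alternative would be an anti-Michael attack at C4. Protonation at C4 gives the conjugated dienone, and the hindered C6 silyl ether is then removed; no stereocentre is involved.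

Step 11
Reactants: 21 orsellinic acid
Product: 22 tert-butyldimethylsilyl 2,4-bis[(tert-butyldimethylsilyl)oxy]-6-methylbenzoate
Conditions: TBSCl, imidazole, DMF, rt
Reagents that add atoms: tert-butyldimethylsilyl chloride, CC(C)(C)[Si](C)(C)Cl
Why: Exhaustive silylation of both phenols and the carboxylic acid under standard imidazole catalysis.

Step 12
Reactants: 22 tert-butyldimethylsilyl 2,4-bis[(tert-butyldimethylsilyl)oxy]-6-methylbenzoate
Product: 23 2,4-bis[(tert-butyldimethylsilyl)oxy]-6-methylbenzoyl chloride
Conditions: (COCl)2, DMF (cat.), CH2Cl2, 0 °C → rt; used crude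
Reagents that add atoms: oxalyl chloride, O=C(Cl)C(Cl)=O
Why: The chloroiminium salt from oxalyl chloride and DMF converts a silyl ester directly into the acid chloride under neutral conditions, leaving the aryl silyl ethers in place.

Step 13
Reactants: 20 (6R,7R)-6,7-dihydroxy-7-methyl-3-[(2S,3R)-3-methyloxiran-2-yl]-6,7-dihydro-1H-isochromen-8(5H)-one; 23 2,4-bis[(tert-butyldimethylsilyl)oxy]-6-methylbenzoyl chloride
Product: 24 (6R,7R)-7-hydroxy-7-methyl-3-[(2S,3R)-3-methyloxiran-2-yl]-8-oxo-5,6,7,8-tetrahydro-1H-isochromen-6-yl 2,4-bis[(tert-butyldimethylsilyl)oxy]-6-methylbenzoate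
Conditions: Et3N, DMAP, CH2Cl2, 0 °C → rt
Reagents that add atoms: none
Why: DMAP-catalysed acylation of the secondary C6 hydroxyl; the tertiary C7 hydroxyl beside the ketone is too hindered to compete, the C6–O bond is not broken so configuration is retained, and the amine bases are too weak at this temperature to form the C5 dienolate.

Step 14
Reactants: 24 (6R,7R)-7-hydroxy-7-methyl-3-[(2S,3R)-3-methyloxiran-2-yl]-8-oxo-5,6,7,8-tetrahydro-1H-isochromen-6-yl 2,4-bis[(tert-butyldimethylsilyl)oxy]-6-methylbenzoate
Product: 25 (6R,7R)-7-hydroxy-7-methyl-3-[(2S,3R)-3-methyloxiran-2-yl]-8-oxo-5,6,7,8-tetrahydro-1H-isochromen-6-yl 2,4-dihydroxy-6-methylbenzoate (CNP0323247.1)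
Conditions: n-Bu4NF, AcOH (1:1), THF, 0 °C
Reagents that add atoms: none
Why: Aryl silyl ethers, especially one ortho to an ester carbonyl, are cleaved by fluoride at 0 °C; the acetic acid buffer keeps the medium non-basic, so the C6 ester is not eliminated and the epoxide, enol ether and α-ketol are left alone.

## Compound list

1 | (E)-crotyl alcohol | C/C=C/CO | starting material
2 | [(2R,3R)-3-methyloxiran-2-yl]methanol | OC[C@H]1O[C@@H]1C | intermediate
3 | (2S,3R)-3-methyloxirane-2-carbaldehyde (not isolated) | O=C[C@H]1O[C@@H]1C | intermediate
4 | (2R,3R)-2-ethynyl-3-methyloxirane | C#C[C@H]1O[C@@H]1C | intermediate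
5 | (R)-4-[(tert-butyldimethylsilyl)oxy]cyclopent-2-en-1-one | O=C1C=C[C@H](O[Si](C)(C)C(C)(C)C)C1 | starting material
6 | (R)-4-[(tert-butyldimethylsilyl)oxy]-2-iodocyclopent-2-en-1-one | O=C1C(I)=C[C@H](O[Si](C)(C)C(C)(C)C)C1 | intermediate
7 | (tributylstannyl)methanol | CCCC[Sn](CCCC)(CCCC)CO | starting material
8 | (R)-4-[(tert-butyldimethylsilyl)oxy]-2-(hydroxymethyl)cyclopent-2-en-1-one | O=C1C(CO)=C[C@H](O[Si](C)(C)C(C)(C)C)C1 | intermediate
9 | (R)-4-[(tert-butyldimethylsilyl)oxy]-2-{[(tert-butyldimethylsilyl)oxy]methyl}cyclopent-2-en-1-one | O=C1C(CO[Si](C)(C)C(C)(C)C)=C[C@H](O[Si](C)(C)C(C)(C)C)C1 | intermediate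
10 | {[(2R,3R)-3-methyloxiran-2-yl]ethynyl}lithium (not isolated) | [Li]C#C[C@H]1O[C@@H]1C | intermediate
11 | (1R,4R)-4-[(tert-butyldimethylsilyl)oxy]-2-{[(tert-butyldimethylsilyl)oxy]methyl}-1-{[(2R,3R)-3-methyloxiran-2-yl]ethynyl}cyclopent-2-en-1-ol (hydroxyl cis to the ring silyloxy group) | O[C@]1(C#C[C@H]2O[C@@H]2C)C(CO[Si](C)(C)C(C)(C)C)=C[C@H](O[Si](C)(C)C(C)(C)C)C1 | intermediate
12 | (R)-5-[(tert-butyldimethylsilyl)oxy]-2-{[(tert-butyldimethylsilyl)oxy]methyl}-3-{[(2R,3R)-3-methyloxiran-2-yl]ethynyl}cyclopent-2-en-1-one | O=C1C(CO[Si](C)(C)C(C)(C)C)=C(C#C[C@H]2O[C@@H]2C)C[C@H]1O[Si](C)(C)C(C)(C)C | intermediate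
13 | ethyl vinyl ether | C=COCC | starting material
14 | (1-ethoxyvinyl)lithium (not isolated) | [Li]C(=C)OCC | intermediate
15 | (1S,5R)-5-[(tert-butyldimethylsilyl)oxy]-2-{[(tert-butyldimethylsilyl)oxy]methyl}-1-(1-ethoxyvinyl)-3-{[(2R,3R)-3-methyloxiran-2-yl]ethynyl}cyclopent-2-en-1-ol (not isolated) | CCOC(=C)[C@]1(O)C(CO[Si](C)(C)C(C)(C)C)=C(C#C[C@H]2O[C@@H]2C)C[C@H]1O[Si](C)(C)C(C)(C)C | intermediate
16 | 1-[(1S,5R)-5-[(tert-butyldimethylsilyl)oxy]-2-{[(tert-butyldimethylsilyl)oxy]methyl}-1-hydroxy-3-{[(2R,3R)-3-methyloxiran-2-yl]ethynyl}cyclopent-2-en-1-yl]ethan-1-one (hydroxyl cis to the ring silyloxy group) | CC(=O)[C@]1(O)C(CO[Si](C)(C)C(C)(C)C)=C(C#C[C@H]2O[C@@H]2C)C[C@H]1O[Si](C)(C)C(C)(C)C | intermediate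
17 | (5R,6R)-5-[(tert-butyldimethylsilyl)oxy]-2-{[(tert-butyldimethylsilyl)oxy]methyl}-6-hydroxy-6-methyl-3-{[(2R,3R)-3-methyloxiran-2-yl]ethynyl}cyclohex-2-en-1-one | CC(C)(C)[Si](C)(C)O[C@@H]1CC(C#C[C@H]2O[C@@H]2C)=C(CO[Si](C)(C)C(C)(C)C)C(=O)[C@]1(C)O | intermediate
18 | (5R,6R)-5-[(tert-butyldimethylsilyl)oxy]-6-hydroxy-2-(hydroxymethyl)-6-methyl-3-{[(2R,3R)-3-methyloxiran-2-yl]ethynyl}cyclohex-2-en-1-one (not isolated) | CC(C)(C)[Si](C)(C)O[C@@H]1CC(C#C[C@H]2O[C@@H]2C)=C(CO)C(=O)[C@]1(C)O | intermediate
19 | (6R,7R)-6-[(tert-butyldimethylsilyl)oxy]-7-hydroxy-7-methyl-3-[(2S,3R)-3-methyloxiran-2-yl]-6,7-dihydro-1H-isochromen-8(5H)-one (not isolated) | CC(C)(C)[Si](C)(C)O[C@@H]1CC2=C(COC([C@H]3O[C@@H]3C)=C2)C(=O)[C@]1(C)O | intermediate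
20 | (6R,7R)-6,7-dihydroxy-7-methyl-3-[(2S,3R)-3-methyloxiran-2-yl]-6,7-dihydro-1H-isochromen-8(5H)-one | O[C@@H]1CC2=C(COC([C@H]3O[C@@H]3C)=C2)C(=O)[C@]1(C)O | intermediate
21 | orsellinic acid (2,4-dihydroxy-6-methylbenzoic acid) | Cc1cc(O)cc(O)c1C(=O)O | starting material
22 | tert-butyldimethylsilyl 2,4-bis[(tert-butyldimethylsilyl)oxy]-6-methylbenzoate | Cc1cc(O[Si](C)(C)C(C)(C)C)cc(O[Si](C)(C)C(C)(C)C)c1C(=O)O[Si](C)(C)C(C)(C)C | intermediate
23 | 2,4-bis[(tert-butyldimethylsilyl)oxy]-6-methylbenzoyl chloride | Cc1cc(O[Si](C)(C)C(C)(C)C)cc(O[Si](C)(C)C(C)(C)C)c1C(Cl)=O | intermediate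
24 | (6R,7R)-7-hydroxy-7-methyl-3-[(2S,3R)-3-methyloxiran-2-yl]-8-oxo-5,6,7,8-tetrahydro-1H-isochromen-6-yl 2,4-bis[(tert-butyldimethylsilyl)oxy]-6-methylbenzoate | Cc1cc(O[Si](C)(C)C(C)(C)C)cc(O[Si](C)(C)C(C)(C)C)c1C(=O)O[C@@H]1CC2=C(COC([C@H]3O[C@@H]3C)=C2)C(=O)[C@]1(C)O | intermediate
25 | (6R,7R)-7-hydroxy-7-methyl-3-[(2S,3R)-3-methyloxiran-2-yl]-8-oxo-5,6,7,8-tetrahydro-1H-isochromen-6-yl 2,4-dihydroxy-6-methylbenzoate | Cc1cc(O)cc(O)c1C(=O)O[C@@H]1CC2=C(COC([C@H]3O[C@@H]3C)=C2)C(=O)[C@]1(C)O | target

## Step count and least certain steps

Total: 14 steps. Longest linear sequence: 10 steps (5 → 25 through steps 3 to 10, 13 and 14). The epoxyalkyne branch (steps 1 and 2) joins at step 6, and the aroyl chloride branch (steps 11 and 12) joins at step 13.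

**Step 9 (key step).** The most likely failures are three. The shift may stop short of equilibrium or be diverted by migration of the alkenyl carbon C8a. Part of the material may rearrange through a non-chelated arrangement, which erodes the C7 configuration. The propargylic epoxide may be opened slowly by the Lewis acid at the temperature needed for a hindered tertiary alkoxide to exchange onto aluminium.

The fallback changes both the precursor and the mode of activation. It sets out from 12 and returns at 17.
- Wittig ethylidenation of 12 (Ph3P=CHCH3, THF) should give the (5R)-1-ethylidene-5-silyloxy-2-(silyloxymethyl)-3-alkynylcyclopent-2-ene F1 as an E/Z mixture.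
- Dihydroxylation of the exocyclic alkene (OsO4 cat., N-methylmorpholine N-oxide) from the face opposite the silyloxy group should give the 1-(1-hydroxyethyl)cyclopentene-1-ol F2, with the tertiary hydroxyl trans to the silyloxy group.
- Oxidation of the secondary carbinol with Dess–Martin periodinane should give the (1R,5R)-acetyl carbinol F3, the C1 epimer of 16.
- A non-chelating base (catalytic KO-t-Bu with 18-crown-6 in toluene) should then promote the acyloin shift through the dipole-opposed anti arrangement of alkoxide and carbonyl. Inverting both the carbinol configuration and the O–C–C=O geometry leads to the same C7 configuration, and no Lewis acid meets the epoxide.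

**Step 7.** The chromium reagent is mildly acidic, so the process at risk is opening of the propargylic epoxide. A second risk is ionisation of the doubly activated tertiary alcohol toward dehydration in place of the [3,3] shift.

The fallback separates transposition from oxidation. It sets out from 11 and returns at 12. A catalytic 1,3-transposition of the allylic alcohol with Ph3SiOReO3 in ether at low temperature should give the secondary (1S,5R)-5-silyloxy-2-(silyloxymethyl)-3-alkynylcyclopent-2-en-1-ol F4, pulled over by conjugation with the alkyne. Either carbinol epimer serves. Oxidation with Dess–Martin periodinane then gives 12.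

**Step 8.** The strongly basic vinyllithium may deprotonate C5–H or the γ-position C4–H in place of adding. That would return starting material with loss of configuration at the silyloxy carbon, or expel silanolate. The acid hydrolysis could also ionise the tertiary allylic alcohol.

The fallback uses a different acetyl equivalent and no acid. It sets out from 12 and returns at 16. Isopropenylmagnesium bromide with CeCl3 should add anti to the silyloxy group to give the (1S,5R)-1-isopropenyl carbinol F5. Lemieux–Johnson cleavage (OsO4 cat., NaIO4, 2,6-lutidine, aqueous dioxane) of the unhindered 1,1-disubstituted alkene then leaves the methyl ketone 16.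

**Step 10.** The cascade relies on three events in one flask. The likely failure is slow cleavage of the hindered C6 silyl ether, which leaves the cyclised ketol exposed to basic fluoride long enough for retro-aldol or acyloin scrambling. Silyl migration to the tertiary oxygen is a second possibility.

The fallback separates the events and changes the first cleavage from fluoride to acid. It sets out from 17 and returns at 20. Catalytic camphorsulfonic acid in methanol at 0 °C should remove only the primary silyl ether, giving 18, which is isolated. Catalytic DBU in CH2Cl2 then closes the pyran to 19 while the C6 oxygen is still silylated. HF·pyridine buffered with pyridine finally gives 20 without a basic medium. No compound outside the list is made (entry F0).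

**Step 13.** Both partners are hindered: a 2,6-disubstituted aroyl chloride with a bulky ortho silyloxy group, and a hydroxyl next to a quaternary carbon. The likely failure is stalled acyl transfer. Forcing conditions would then bring on amine-induced elimination at C6.

The fallback changes the acyl donor and the unmasking chemistry. It sets out from 21 and 20 and returns at 25. Acetylation of 21 (Ac2O, pyridine, aqueous work-up) should give 2,4-diacetoxy-6-methylbenzoic acid F6. Oxalyl chloride with catalytic DMF should convert it into 2,4-diacetoxy-6-methylbenzoyl chloride F7, a smaller and more electrophilic donor. Acylation of 20 (Et3N, DMAP) should give the diacetyl orsellinate ester F8. The aryl acetates are then removed with NH4OAc in aqueous methanol at room temperature, conditions under which the hindered C6 benzoate should persist, to give 25.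

## Further compounds

F1 | step 9 | (5R)-5-[(tert-butyldimethylsilyl)oxy]-2-{[(tert-butyldimethylsilyl)oxy]methyl}-1-ethylidene-3-{[(2R,3R)-3-methyloxiran-2-yl]ethynyl}cyclopent-2-ene (E/Z mixture) | CC=C1C(CO[Si](C)(C)C(C)(C)C)=C(C#C[C@H]2O[C@@H]2C)C[C@H]1O[Si](C)(C)C(C)(C)C
F2 | step 9 | (5R)-5-[(tert-butyldimethylsilyl)oxy]-2-{[(tert-butyldimethylsilyl)oxy]methyl}-1-(1-hydroxyethyl)-3-{[(2R,3R)-3-methyloxiran-2-yl]ethynyl}cyclopent-2-en-1-ol, tertiary hydroxyl trans to the ring silyloxy group, side-chain carbinol as a mixture | CC(O)[C@@]1(O)C(CO[Si](C)(C)C(C)(C)C)=C(C#C[C@H]2O[C@@H]2C)C[C@H]1O[Si](C)(C)C(C)(C)C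
F3 | step 9 | 1-[(1R,5R)-5-[(tert-butyldimethylsilyl)oxy]-2-{[(tert-butyldimethylsilyl)oxy]methyl}-1-hydroxy-3-{[(2R,3R)-3-methyloxiran-2-yl]ethynyl}cyclopent-2-en-1-yl]ethan-1-one | CC(=O)[C@@]1(O)C(CO[Si](C)(C)C(C)(C)C)=C(C#C[C@H]2O[C@@H]2C)C[C@H]1O[Si](C)(C)C(C)(C)C
F4 | step 7 | (1S,5R)-5-[(tert-butyldimethylsilyl)oxy]-2-{[(tert-butyldimethylsilyl)oxy]methyl}-3-{[(2R,3R)-3-methyloxiran-2-yl]ethynyl}cyclopent-2-en-1-ol | O[C@H]1C(CO[Si](C)(C)C(C)(C)C)=C(C#C[C@H]2O[C@@H]2C)C[C@H]1O[Si](C)(C)C(C)(C)C
F5 | step 8 | (1S,5R)-5-[(tert-butyldimethylsilyl)oxy]-2-{[(tert-butyldimethylsilyl)oxy]methyl}-3-{[(2R,3R)-3-methyloxiran-2-yl]ethynyl}-1-(prop-1-en-2-yl)cyclopent-2-en-1-ol | CC(=C)[C@]1(O)C(CO[Si](C)(C)C(C)(C)C)=C(C#C[C@H]2O[C@@H]2C)C[C@H]1O[Si](C)(C)C(C)(C)C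
F0 | step 10 | none | none
F6 | step 13 | 2,4-diacetoxy-6-methylbenzoic acid | CC(=O)Oc1cc(C)c(C(=O)O)c(OC(C)=O)c1
F7 | step 13 | 2,4-diacetoxy-6-methylbenzoyl chloride | CC(=O)Oc1cc(C)c(C(Cl)=O)c(OC(C)=O)c1
F8 | step 13 | (6R,7R)-7-hydroxy-7-methyl-3-[(2S,3R)-3-methyloxiran-2-yl]-8-oxo-5,6,7,8-tetrahydro-1H-isochromen-6-yl 2,4-diacetoxy-6-methylbenzoate | CC(=O)Oc1cc(C)c(C(=O)O[C@@H]2CC3=C(COC([C@H]4O[C@@H]4C)=C3)C(=O)[C@]2(C)O)c(OC(C)=O)c1
A1 | alternative 1 | (4R,5R,7Z)-7-iodo-4-methyl-9-[(2S,3R)-3-methyloxiran-2-yl]-4,5-bis[(triethylsilyl)oxy]nona-1,7-diene-3,9-dione | CC[Si](CC)(CC)O[C@H](C/C(I)=C/C(=O)[C@H]1O[C@@H]1C)[C@@](C)(O[Si](CC)(CC)CC)C(=O)C=C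
A2 | alternative 1 | (6R,7R)-7-methyl-3-[(2S,3R)-3-methyloxiran-2-yl]-6,7-bis[(triethylsilyl)oxy]-6,7-dihydro-1H-isochromen-8(5H)-one | CC[Si](CC)(CC)O[C@@H]1CC2=C(COC([C@H]3O[C@@H]3C)=C2)C(=O)[C@]1(C)O[Si](CC)(CC)CC
A3 | alternative 2 | (5R,6R)-5,6-bis[(tert-butyldimethylsilyl)oxy]-6-methylcyclohex-2-en-1-one | CC(C)(C)[Si](C)(C)O[C@@H]1CC=CC(=O)[C@]1(C)O[Si](C)(C)C(C)(C)C
A4 | alternative 2 | dimethyl[(E)-pent-3-en-1-yn-1-yl]alane | C/C=C/C#C[Al](C)C
A5 | alternative 2 | formaldehyde | C=O
A6 | alternative 2 | (2R,3R,5R,6R)-5,6-bis[(tert-butyldimethylsilyl)oxy]-2-(hydroxymethyl)-6-methyl-3-[(E)-pent-3-en-1-yn-1-yl]cyclohexan-1-one | CC(C)(C)[Si](C)(C)O[C@@H]1C[C@@H](C#C/C=C/C)[C@H](CO)C(=O)[C@]1(C)O[Si](C)(C)C(C)(C)C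
A7 | alternative 3 | (2R)-2-methyl-3-{4-methyl-6-[(2S,3R)-3-methyloxiran-2-yl]-2H-pyran-3-yl}-3-oxo-2-[(triethylsilyl)oxy]propanal | O=C[C@@](C)(O[Si](CC)(CC)CC)C(=O)C1=C(C)C=C([C@H]2O[C@@H]2C)OC1
A8 | alternative 3 | (6R,7R)-6-hydroxy-7-methyl-3-[(2S,3R)-3-methyloxiran-2-yl]-7-[(triethylsilyl)oxy]-6,7-dihydro-1H-isochromen-8(5H)-one | O[C@@H]1CC2=C(COC([C@H]3O[C@@H]3C)=C2)C(=O)[C@]1(C)O[Si](CC)(CC)CC
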